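**Plan**

1. Retrosynthesis: the 1,10-epoxide is taken back to the C1=C10 alkene of a dienol. The unit C10=C1–C2=C3 of the ten-membered ring C1–C10 (ring-trans, then ring-cis) is folded back into a cis-fused cyclobutene C10–C1=C2–C3 on the eight-membered ring C3–C10 by re-forming the C3–C10 bond (reverse 4π opening).
2. The eight-membered ring is then cut at C6–C7 together with the lactone O–C12 bond (alkenyl iodide plus aldehyde), and further at C11–C13/C7–I, C7–C8, C4–CH3, C5–C6, C8–C9 and C10–C14, back to cyclobut-3-ene-1,2-dicarboxylic anhydride.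
3. Forward: the cyclobutene is made first ([2+2], dechlorination), both arms are grown on it, the eight-membered ring and the butenolide close in one operation, the ten-membered ring arises by electrocyclic opening, and the 1,10-epoxide comes last.
4. Stereochemistry: cyclobutene centres from desymmetrising methanolysis (erased later); C8 from catalytic asymmetric alkynylation; the side-chain centre from (R)-2-methylbutanoic acid; C4/C5 from tartrate-controlled epoxidation; C6 from Felkin–Anh addition to the epoxy aldehyde; C1/C10 from a second tartrate-controlled epoxidation.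
5. Alkene geometry: Z-C4=C5 from syn cuprate addition to an ynoate; C1=C10 and C2=C3 from the torquoselectivity of the ring opening.

Key step: step 26

Remark: germacranolide numbering is used throughout (ring C1–C10, lactone carbons C11–C13, C14 on C10, C15 = methyl on C4).
Assumption: quinine is taken to give hemiester (1S,2R)-5 and (R,R)-ProPhenol the (8S)-carbinol 21; if the sense is opposite, quinidine or the (S,S)-ligand is used, and for the cyclobutene either series would serve because both of its stereocentres are erased in step 26.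

**Route**

Step 1
Reactants: 1 maleic anhydride; 2 cis-1,2-dichloroethene
Product: 3 cis-fused 6,7-dichloro-3-oxabicyclo[3.2.0]heptane-2,4-dione (chlorine epimers)
Conditions: hν (Pyrex), benzophenone (sensitiser), EtOAc, rt
Reagents that add atoms: none
Why: Triplet-sensitised [2+2] photocycloaddition of the anhydride C=C to the alkene gives the cyclobutane, the five-membered anhydride enforcing the cis ring fusion; the chlorine configuration is irrelevant because both chlorines are removed next.

Step 2
Reactants: 3 dichloro anhydride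
Product: 4 cis-cyclobut-3-ene-1,2-dicarboxylic anhydride (meso)
Conditions: Zn dust (activated), Ac2O, toluene, 85 °C
Reagents that add atoms: none
Why: Reductive 1,2-elimination of the vicinal dichloride by zinc is the standard entry to this cyclobutene anhydride and leaves the cis ring fusion untouched.

Step 3
Reactants: 4 meso anhydride
Product: 5 (1S,2R)-2-(methoxycarbonyl)cyclobut-3-ene-1-carboxylic acid
Conditions: quinine (1.1 equiv), MeOH (3 equiv), toluene, −55 °C
Reagents that add atoms: methanol CO
Why: Cinchona-alkaloid-mediated desymmetrising methanolysis of a meso anhydride should differentiate the enantiotopic carbonyl groups and so fix both cyclobutene stereocentres in one step.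

Step 4
Reactants: 5 hemiester
Product: 7 (1S,5R)-3-oxabicyclo[3.2.0]hept-6-en-2-one, via hydroxy acid 6 (not isolated)
Conditions: LiBEt3H (3.2 equiv), THF, −78 → 0 °C; then 2 M HCl, rt
Reagents that add atoms: none
Why: LiBEt3H reduces the methyl ester but not the lithium carboxylate, and acidification lactonises the cis hydroxy acid, so the lactone carbonyl (future C9) sits on C10 and the CH2O carbon (future C4) on C3.

Step 5
Reactants: 7 lactone
Product: 8 (1S,5R)-1-(hydroxymethyl)-3-oxabicyclo[3.2.0]hept-6-en-2-one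
Conditions: LiN(iPr)2, THF, −78 °C; CH2O (gas, from paraformaldehyde), −78 → −40 °C
Reagents that add atoms: formaldehyde C=O
Why: Aldol reaction of the lactone enolate (a cross-conjugated dienolate that reacts at its α-carbon) with formaldehyde builds quaternary C10; because the lactone must stay cis-fused, C14 can only enter on the exo face, which leaves C9 and C4 cis.

Step 6
Reactants: 8 hydroxymethyl lactone
Product: 9 (1S,5R)-1-[(tert-butyldiphenylsilyloxy)methyl]-3-oxabicyclo[3.2.0]hept-6-en-2-one
Conditions: TBDPSCl, imidazole, DMF, rt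
Reagents that add atoms: tert-butyl(chloro)diphenylsilane CC(C)(C)[Si](Cl)(c1ccccc1)c1ccccc1
Why: Routine silylation of the primary alcohol gives an acid- and base-stable C14 ether that is carried to step 24.

Step 7
Reactants: 9 silyl ether lactone
Product: 10 (1S,5R)-1-[(tert-butyldiphenylsilyloxy)methyl]-3-oxabicyclo[3.2.0]hept-6-en-2-ol (lactol anomers)
Conditions: i-Bu2AlH, CH2Cl2, −78 °C
Reagents that add atoms: none
Why: Partial reduction of a γ-lactone to the lactol at low temperature is standard; the lactol is kept cold and used at once because its open form is a 3-formylcyclobutene.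

Step 8
Reactants: 10 lactol
Product: 11 cyclobutene alcohol with CH2OH (C4) on C3 and 2-methoxyvinyl (C9=C8; E/Z mixture) and CH2OTBDPS (C14) on C10; C4 and C9 cis
Conditions: MeOCH2PPh3Cl, KN(SiMe3)2, THF, −20 → 0 °C
Reagents that add atoms: (methoxymethyl)triphenylphosphonium chloride COC[P+](c1ccccc1)(c1ccccc1)c1ccccc1.[Cl-]
Why: Wittig methoxymethylenation of the lactol through its open hydroxy aldehyde adds C8 and at the same time frees the C4 hydroxyl; a reactive ylide at low temperature should trap the aldehyde faster than the cyclobutene can open.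

Step 9
Reactants: 11 alcohol
Product: 12 aldehyde (C4 = CHO on C3)
Conditions: Dess–Martin periodinane, pyridine, CH2Cl2, 0 °C
Reagents that add atoms: none
Why: Buffered Dess–Martin oxidation tolerates the enol ether and avoids base, so the C3 stereocentre α to the new aldehyde should survive; the aldehyde is used cold without storage.

Step 10
Reactants: 12 aldehyde
Product: 13 1,1-dibromoalkene (C3–CH=CBr2)
Conditions: CBr4, PPh3, Zn dust, CH2Cl2, 0 °C
Reagents that add atoms: carbon tetrabromide BrC(Br)(Br)Br
Why: Ramirez dibromo-olefination (first half of the Corey–Fuchs sequence) is non-basic and fast at 0 °C, which suits an epimerisable, thermally labile aldehyde.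

Step 11
Reactants: 13 dibromoalkene
Product: 15 methyl ynoate (C3–C4≡C5–C6O2Me), via lithium acetylide 14 (not isolated)
Conditions: n-BuLi (2.1 equiv), THF, −78 °C; then ClCO2Me, −78 → −20 °C
Reagents that add atoms: methyl chloroformate COC(=O)Cl
Why: Bromine–lithium exchange and Fritsch–Buttenberg–Wiechell rearrangement (Corey–Fuchs) give the lithium acetylide, which is acylated in the same flask to introduce C6.

Step 12
Reactants: 15 ynoate
Product: 16 methyl (Z)-enoate (C3 and C6 cis across C4=C5, CH3 on C4)
Conditions: Me2CuLi (from CuI and MeLi), THF, −78 °C; MeOH quench at −78 °C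
Reagents that add atoms: lithium dimethylcuprate [Li+].C[Cu-]C
Why: Syn conjugate addition of the cuprate to a 2-ynoate and low-temperature protonation with retention place the original alkyne substituent (C3) cis to the ester, the classical route to nerol-type Z-trisubstituted enoates.

Step 13
Reactants: 16 enoate
Product: 17 (Z)-allylic alcohol (C6 = CH2OH)
Conditions: i-Bu2AlH, CH2Cl2, −78 °C
Reagents that add atoms: none
Why: 1,2-Reduction of the enoate by i-Bu2AlH gives the allylic alcohol without touching the enol ether, the silyl ether or the alkene geometry.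

Step 14
Reactants: 17 allylic alcohol enol ether
Product: 18 hydroxy aldehyde (C10–CH2–CHO, C8 = CHO; C6–OH free)
Conditions: oxalic acid, THF/H2O, rt
Reagents that add atoms: water O
Why: Mild acid hydrolysis of the methyl enol ether completes the one-carbon homologation to the C9H2–C8HO arm; this aldehyde is no longer on the ring and is stable.

Step 15
Reactants: 18 hydroxy aldehyde
Product: 19 TBS ether aldehyde (C6–OTBS, C8 = CHO)
Conditions: TBSCl, imidazole, CH2Cl2, 0 °C
Reagents that add atoms: tert-butyl(chloro)dimethylsilane CC(C)(C)[Si](C)(C)Cl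
Why: Silylation masks the allylic alcohol with a group that can later be removed in the presence of the neopentyl TBDPS ether.

Step 16
Reactants: 19 aldehyde; 20 methyl propiolate
Product: 21 (8S)-γ-hydroxy ynoate (C8(OH)–C7≡C11–C12O2Me)
Conditions: (R,R)-ProPhenol (20 mol %), Me2Zn, Ph3PO (40 mol %), toluene, 4 °C
Reagents that add atoms: none
Why: Zinc–ProPhenol-catalysed asymmetric alkynylation adds the propiolate zinc acetylide to one face of the aldehyde and sets C8 under reagent control.

Step 17
Reactants: 21 propargylic alcohol; 22 (R)-2-methylbutanoic acid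
Product: 23 (8S)-ynoate (R)-2-methylbutanoate
Conditions: DCC, DMAP (cat.), CH2Cl2, 0 °C
Reagents that add atoms: none
Why: Steglich esterification at 0 °C with little DMAP installs the side chain with retention at C8 and should not epimerise the α-centre of the acid.

Step 18
Reactants: 23 ynoate ester
Product: 25 (Z)-β-iodo enoate with CH2OH (C13) on C11 and iodine on C7 cis to CO2Me, via silyl iodoallenoate 24 (not isolated)
Conditions: Me3SiI, CH2Cl2, −78 °C; then CH2O (THF solution), BF3·OEt2 (20 mol %), −78 → −40 °C; aqueous citric acid work-up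
Reagents that add atoms: iodotrimethylsilane C[Si](C)(C)I; formaldehyde C=O
Why: Proposed new method: iodide from Me3SiI adds in conjugate fashion to C7 to give silyl iodoallenoate 24, whose C11 undergoes a BF3-catalysed Mukaiyama-type aldol with formaldehyde, the electrophile being expected to enter anti to the large iodine atom (as the proton does in the anti-hydroiodination of 2-alkynoates) so that iodine ends cis to CO2Me; the closest known reaction type is the iodide/aldol (β-iodo Morita–Baylis–Hillman) reaction of terminal propiolates and ynones, which has not been shown for an internal γ-acyloxy ynoate with formaldehyde.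

Step 19
Reactants: 25 allylic alcohol
Product: 26 C13 acetate
Conditions: Ac2O, pyridine, CH2Cl2, 0 °C
Reagents that add atoms: acetic anhydride CC(=O)OC(C)=O
Why: Prompt acetylation installs the C13 acetate of the target and stops acyl migration from the neighbouring C8 ester.

Step 20
Reactants: 26 bis-silyl ether
Product: 27 (Z)-allylic alcohol (C6–OH free)
Conditions: HF·pyridine, pyridine, THF, 0 °C
Reagents that add atoms: none
Why: Buffered HF·pyridine cleaves the primary allylic TBS ether much faster than the neopentyl TBDPS ether and spares both esters and the alkenyl iodide.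

Step 21
Reactants: 27 allylic alcohol
Product: 28 (4R,5S)-epoxy alcohol
Conditions: Ti(OiPr)4 (20 mol %), L-(+)-diethyl tartrate (24 mol %), t-BuOOH, 4 Å MS, CH2Cl2, −20 °C
Reagents that add atoms: tert-butyl hydroperoxide CC(C)(C)OO
Why: Sharpless asymmetric epoxidation of the Z-trisubstituted allylic alcohol with the L-(+)-tartrate should give the (4R,5S)-epoxide, the same facial sense that converts nerol into (2S,3R)-epoxynerol; no other alkene in 27 is an allylic alcohol.

Step 22
Reactants: 28 epoxy alcohol
Product: 29 epoxy aldehyde (C6 = CHO; epoxide as in the target)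
Conditions: Dess–Martin periodinane, pyridine, CH2Cl2, 0 °C
Reagents that add atoms: none
Why: Buffered Dess–Martin oxidation gives the α,β-epoxy aldehyde without epimerisation or epoxide opening; it is used directly.

Step 23
Reactants: 29 iodo enoate epoxy aldehyde
Product: 31 TBDPS-protected cis-fused bicyclo[6.2.0]dec-9-ene butenolide ((6S); lactone O on C6), via hydroxy ester 30 (not isolated)
Conditions: CrCl2, NiCl2 (1 mol %), DMSO/THF, rt, 2 mM
Reagents that add atoms: none
Why: In this Nozaki–Hiyama–Kishi reaction zerovalent nickel inserts into the C7–I bond and transmetalation to chromium gives an alkenylchromium species that adds to the C6 aldehyde anti to the epoxide C–O bond (Felkin–Anh), setting (6S); the resulting alkoxide lactonises onto the cis CO2Me, and the cis-fused cyclobutene and the cis-epoxide act as turn elements for the eight-membered ring.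

Step 24
Reactants: 31 silyl ether
Product: 32 C14 primary alcohol
Conditions: Bu4NF, AcOH, THF, 0 °C → rt
Reagents that add atoms: none
Why: Acetic-acid-buffered fluoride removes the TBDPS group under near-neutral conditions that the epoxide, the acetate, the ester and the butenolide γ-hydrogen should tolerate.

Step 25
Reactants: 32 alcohol
Product: 33 cis-fused bicyclo[6.2.0]dec-9-ene with formyl (C14) on C10, 4,5-epoxide and butenolide in place
Conditions: Dess–Martin periodinane, pyridine, CH2Cl2, 0 °C
Reagents that add atoms: none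
Why: Oxidation of the neopentyl alcohol at 0 °C gives the non-enolisable formyl cyclobutene, which is isolated cold and carried straight into the ring opening.

Step 26
Reactants: 33 formyl cyclobutene
Product: 34 ten-membered dienal (C1=C10 ring-trans with C14 formyl on C10, C2=C3 ring-cis, 4,5-epoxide)
Conditions: toluene (5 mM), 60 °C, dark
Reagents that add atoms: none
Why: Heating opens the cyclobutene C10–C1=C2–C3 by a thermally allowed conrotatory 4π electrocyclic reaction that cleaves the C3–C10 σ bond and turns C1=C2 into the C10=C1 and C2=C3 double bonds. The closest known reaction type is the thermal opening of cis-bicyclo[6.2.0]dec-9-enes to cis,trans-cyclodeca-1,3-dienes, combined with the established inward rotation of a formyl group on the sp3 carbon of a cyclobutene. No ring is closed: the ten-membered ring C1–C10 arises by ring expansion, through loss of the bond shared by the four- and the eight-membered ring. No stereocentre is created; C3 and C10 become trigonal, so the configuration set in step 3 is erased and only alkene geometry matters. The selectivity needed is torquoselectivity: the C14 formyl group on C10 rotates inward (its π* orbital accepts density from the breaking σ bond), which sends C9 outward (ring-trans C1=C10) and, because C9 and C4 are cis, forces C4 inward (ring-cis C2=C3), whereas the opposite conrotation would have to turn the formyl group outward and C9 inward. The 4,5-epoxide already in place keeps the product a diene and not a cyclisable triene, and the dienal is reduced at once in step 27 so that its 2H-pyran valence isomer and a 1,5-hydrogen shift cannot drain it.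

Step 27
Reactants: 34 dienal
Product: 35 dienol (C14 = CH2OH)
Conditions: NaBH4, CeCl3·7H2O, MeOH, −78 °C
Reagents that add atoms: none
Why: Luche reduction delivers hydride 1,2 to the conjugated aldehyde and should leave the tetrasubstituted butenolide, the esters and both alkenes untouched.

Step 28
Reactants: 35 dienol
Product: 36 target CNP0108300.1 ((1R,4R,5S,6S,8S,10S), 2Z, (R)-2-methylbutanoate)
Conditions: Ti(OiPr)4 (20 mol %), L-(+)-diethyl tartrate (24 mol %), t-BuOOH, 4 Å MS, CH2Cl2, −25 °C
Reagents that add atoms: tert-butyl hydroperoxide CC(C)(C)OO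
Why: Sharpless asymmetric epoxidation acts only on the allylic-alcohol alkene C1=C10, and the L-(+)-tartrate should deliver oxygen to the face that gives (1R,10S); the trans relation of C9 and C2 is carried from the alkene into the epoxide.

**Compound list**

1 | maleic anhydride | O=C1C=CC(=O)O1 | starting material
2 | cis-1,2-dichloroethene | Cl/C=C\Cl | starting material
3 | cis-fused 6,7-dichloro-3-oxabicyclo[3.2.0]heptane-2,4-dione (chlorine epimers) | O=C1OC(=O)[C@@H]2C(Cl)C(Cl)[C@H]12 | intermediate
4 | cis-cyclobut-3-ene-1,2-dicarboxylic anhydride (meso) | O=C1OC(=O)[C@@H]2C=C[C@H]12 | intermediate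
5 | (1S,2R)-2-(methoxycarbonyl)cyclobut-3-ene-1-carboxylic acid | COC(=O)[C@@H]1C=C[C@@H]1C(=O)O | intermediate
6 | (1S,4R)-4-(hydroxymethyl)cyclobut-2-ene-1-carboxylic acid | OC[C@@H]1C=C[C@@H]1C(=O)O | intermediate
7 | (1S,5R)-3-oxabicyclo[3.2.0]hept-6-en-2-one | O=C1OC[C@@H]2C=C[C@H]12 | intermediate
8 | (1S,5R)-1-(hydroxymethyl)-3-oxabicyclo[3.2.0]hept-6-en-2-one | O=C1OC[C@@H]2C=C[C@]12CO | intermediate
9 | (1S,5R)-1-[(tert-butyldiphenylsilyloxy)methyl]-3-oxabicyclo[3.2.0]hept-6-en-2-one | O=C1OC[C@@H]2C=C[C@]12CO[Si](c3ccccc3)(c3ccccc3)C(C)(C)C | intermediate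
10 | lactol of 9 (anomers) | OC1OC[C@@H]2C=C[C@]12CO[Si](c3ccccc3)(c3ccccc3)C(C)(C)C | intermediate
11 | cyclobutene with CH2OH on C3 and 2-methoxyvinyl (E/Z) plus CH2OTBDPS on C10; C4 and C9 cis | OC[C@@H]1C=C[C@@]1(C=COC)CO[Si](c2ccccc2)(c2ccccc2)C(C)(C)C | intermediate
12 | C4 aldehyde of 11 | O=C[C@@H]1C=C[C@@]1(C=COC)CO[Si](c2ccccc2)(c2ccccc2)C(C)(C)C | intermediate
13 | 1,1-dibromoalkene from 12 | BrC(Br)=C[C@@H]1C=C[C@@]1(C=COC)CO[Si](c2ccccc2)(c2ccccc2)C(C)(C)C | intermediate
14 | lithium acetylide (C3–C≡C–Li) | [Li]C#C[C@@H]1C=C[C@@]1(C=COC)CO[Si](c2ccccc2)(c2ccccc2)C(C)(C)C | intermediate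
15 | methyl ynoate (C3–C4≡C5–C6O2Me) | COC(=O)C#C[C@@H]1C=C[C@@]1(C=COC)CO[Si](c2ccccc2)(c2ccccc2)C(C)(C)C | intermediate
16 | methyl (Z)-3-methyl enoate (C3 cis to C6) | COC(=O)/C=C(/C)[C@@H]1C=C[C@@]1(C=COC)CO[Si](c2ccccc2)(c2ccccc2)C(C)(C)C | intermediate
17 | (Z)-allylic alcohol | OC/C=C(/C)[C@@H]1C=C[C@@]1(C=COC)CO[Si](c2ccccc2)(c2ccccc2)C(C)(C)C | intermediate
18 | hydroxy aldehyde (C8 = CHO) | OC/C=C(/C)[C@@H]1C=C[C@@]1(CC=O)CO[Si](c2ccccc2)(c2ccccc2)C(C)(C)C | intermediate
19 | C6-OTBS aldehyde | CC(C)(C)[Si](C)(C)OC/C=C(/C)[C@@H]1C=C[C@@]1(CC=O)CO[Si](c2ccccc2)(c2ccccc2)C(C)(C)C | intermediate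
20 | methyl propiolate | C#CC(=O)OC | starting material
21 | (8S)-γ-hydroxy ynoate | CC(C)(C)[Si](C)(C)OC/C=C(/C)[C@@H]1C=C[C@@]1(C[C@H](O)C#CC(=O)OC)CO[Si](c2ccccc2)(c2ccccc2)C(C)(C)C | intermediate
22 | (R)-2-methylbutanoic acid | CC[C@@H](C)C(=O)O | starting material
23 | (8S)-ynoate (R)-2-methylbutanoate | CC(C)(C)[Si](C)(C)OC/C=C(/C)[C@@H]1C=C[C@@]1(C[C@H](OC(=O)[C@H](C)CC)C#CC(=O)OC)CO[Si](c2ccccc2)(c2ccccc2)C(C)(C)C | intermediate
24 | silyl β-iodoallenoate (ketene acetal; allene axis undefined) | CC(C)(C)[Si](C)(C)OC/C=C(/C)[C@@H]1C=C[C@@]1(C[C@H](OC(=O)[C@H](C)CC)C(I)=C=C(OC)O[Si](C)(C)C)CO[Si](c2ccccc2)(c2ccccc2)C(C)(C)C | intermediate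
25 | (Z)-β-iodo enoate with C13 CH2OH (I cis to CO2Me) | CC(C)(C)[Si](C)(C)OC/C=C(/C)[C@@H]1C=C[C@@]1(C[C@H](OC(=O)[C@H](C)CC)/C(I)=C(\CO)C(=O)OC)CO[Si](c2ccccc2)(c2ccccc2)C(C)(C)C | intermediate
26 | C13 acetate of 25 | CC(C)(C)[Si](C)(C)OC/C=C(/C)[C@@H]1C=C[C@@]1(C[C@H](OC(=O)[C@H](C)CC)/C(I)=C(\COC(C)=O)C(=O)OC)CO[Si](c2ccccc2)(c2ccccc2)C(C)(C)C | intermediate
27 | (Z)-allylic alcohol (C6–OH) | OC/C=C(/C)[C@@H]1C=C[C@@]1(C[C@H](OC(=O)[C@H](C)CC)/C(I)=C(\COC(C)=O)C(=O)OC)CO[Si](c2ccccc2)(c2ccccc2)C(C)(C)C | intermediate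
28 | (4R,5S)-epoxy alcohol | OC[C@@H]2O[C@]2(C)[C@@H]1C=C[C@@]1(C[C@H](OC(=O)[C@H](C)CC)/C(I)=C(\COC(C)=O)C(=O)OC)CO[Si](c3ccccc3)(c3ccccc3)C(C)(C)C | intermediate
29 | epoxy aldehyde (C6 = CHO) | O=C[C@@H]2O[C@]2(C)[C@@H]1C=C[C@@]1(C[C@H](OC(=O)[C@H](C)CC)/C(I)=C(\COC(C)=O)C(=O)OC)CO[Si](c3ccccc3)(c3ccccc3)C(C)(C)C | intermediate
30 | cyclised (6S)-hydroxy ester (C6–OH cis to CO2Me across C7=C11) | CC[C@@H](C)C(=O)O[C@H]1C[C@@]3(CO[Si](c4ccccc4)(c4ccccc4)C(C)(C)C)C=C[C@H]3[C@@]2(C)O[C@H]2[C@@H](O)/C1=C(/COC(C)=O)C(=O)OC | intermediate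
31 | TBDPS-protected cis-fused bicyclo[6.2.0]dec-9-ene butenolide | CC[C@@H](C)C(=O)O[C@H]1C[C@@]3(CO[Si](c4ccccc4)(c4ccccc4)C(C)(C)C)C=C[C@H]3[C@@]2(C)O[C@H]2[C@H]2OC(=O)C(COC(C)=O)=C12 | intermediate
32 | C14 alcohol | CC[C@@H](C)C(=O)O[C@H]1C[C@@]3(CO)C=C[C@H]3[C@@]2(C)O[C@H]2[C@H]2OC(=O)C(COC(C)=O)=C12 | intermediate
33 | C10-formyl cis-fused bicyclo[6.2.0]dec-9-ene (key-step precursor) | CC[C@@H](C)C(=O)O[C@H]1C[C@@]3(C=O)C=C[C@H]3[C@@]2(C)O[C@H]2[C@H]2OC(=O)C(COC(C)=O)=C12 | intermediate
34 | ten-membered dienal (key-step product) | CC[C@@H](C)C(=O)O[C@H]1C/C(C=O)=C/C=C\[C@@]2(C)O[C@H]2[C@H]2OC(=O)C(COC(C)=O)=C12 | intermediate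
35 | ten-membered dienol | CC[C@@H](C)C(=O)O[C@H]1C/C(CO)=C/C=C\[C@@]2(C)O[C@H]2[C@H]2OC(=O)C(COC(C)=O)=C12 | intermediate
36 | CNP0108300.1 | CC[C@@H](C)C(=O)O[C@H]1C[C@@]2(CO)O[C@@H]2/C=C\[C@@]2(C)O[C@H]2[C@H]2OC(=O)C(COC(C)=O)=C12 | target

**Totals**

Total step count: 28. Longest linear sequence: 28 steps (from maleic anhydride).

**Steps most likely to fail**

Step 18 (proposed method). Iodide addition may stall on the internal ynoate, the allenoate may be protonated instead of undergoing the aldol, or formaldehyde may enter syn to iodine and give the alkene geometry that cannot lactonise at C6. The fallback uses established reactions only, sets out from 23 and comes back at 31. Morpholine adds to the ynoate and mild aqueous acid hydrolyses the enamino ester to the β-keto ester F1. Its sodium enolate (NaH, THF) is C-alkylated with 4-methoxybenzyl chloromethyl ether to give the α-alkoxymethyl β-keto ester F2. NaH and Tf2O trap the chelated enolate as the (Z)-enol triflate F3, in which the triflate is cis to CO2Me by construction. DDQ gives the alcohol F4 and Ac2O/pyridine the acetate F5. HF·pyridine, the same L-(+)-tartrate epoxidation and Dess–Martin oxidation then give the allylic alcohol F6, the epoxy alcohol F7 and the epoxy aldehyde F8. CrCl2/NiCl2 couples the alkenyl triflate with the aldehyde and the adduct lactonises to 31.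

Step 23. Oxidative addition at the hindered tetrasubstituted iodide may be slow, so that reduction or oligomerisation competes; chloride from the chromium salts may open the epoxy aldehyde; and the facial selectivity at C6 may be poor. The fallback sets out from 27 and comes back at 31, moving the epoxidation behind the ring closure. MnO2 oxidises 27 to the (Z)-enal F9, whose less hindered, epoxide-free aldehyde is cyclised under the same CrCl2/NiCl2 conditions to the cyclooctene butenolide F10 (the C6 epimers would be separated here). NBS in aqueous DME adds bromine to the exposed face of C4=C5 with water entering at C4, giving the bromohydrin F11. Ag2O then closes the epoxide with inversion at C5, on the face cis to the C6 oxygen, to give 31.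

Step 28. The face of C1=C10 that is attacked may be decided by the conformation of the ten-membered ring and not by the tartrate, and the titanium alkoxide may open the vinyl epoxide. The fallback sets out from 34 and comes back at 36, epoxidising at the aldehyde stage by a different mechanism. Alkaline hydrogen peroxide (H2O2, NaHCO3, MeOH, 0 °C) adds to C1 of the enal and closes to the epoxy aldehyde F12, and NaBH4/CeCl3·7H2O then reduces the aldehyde to 36.

**Further compounds**

F1 | step 18 | β-keto ester (C7 ketone, C11 = CH2) | CC(C)(C)[Si](C)(C)OC/C=C(/C)[C@@H]1C=C[C@@]1(C[C@H](OC(=O)[C@H](C)CC)C(=O)CC(=O)OC)CO[Si](c2ccccc2)(c2ccccc2)C(C)(C)C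
F2 | step 18 | α-[(4-methoxybenzyloxy)methyl] β-keto ester (C11 epimers) | CC(C)(C)[Si](C)(C)OC/C=C(/C)[C@@H]1C=C[C@@]1(C[C@H](OC(=O)[C@H](C)CC)C(=O)C(COCc2ccc(OC)cc2)C(=O)OC)CO[Si](c2ccccc2)(c2ccccc2)C(C)(C)C
F3 | step 18 | (Z)-enol triflate with C13 PMB ether (OTf cis to CO2Me) | CC(C)(C)[Si](C)(C)OC/C=C(/C)[C@@H]1C=C[C@@]1(C[C@H](OC(=O)[C@H](C)CC)/C(OS(=O)(=O)C(F)(F)F)=C(\COCc2ccc(OC)cc2)C(=O)OC)CO[Si](c2ccccc2)(c2ccccc2)C(C)(C)C
F4 | step 18 | (Z)-enol triflate with C13 alcohol | CC(C)(C)[Si](C)(C)OC/C=C(/C)[C@@H]1C=C[C@@]1(C[C@H](OC(=O)[C@H](C)CC)/C(OS(=O)(=O)C(F)(F)F)=C(\CO)C(=O)OC)CO[Si](c2ccccc2)(c2ccccc2)C(C)(C)C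
F5 | step 18 | (Z)-enol triflate with C13 acetate (triflate counterpart of 26) | CC(C)(C)[Si](C)(C)OC/C=C(/C)[C@@H]1C=C[C@@]1(C[C@H](OC(=O)[C@H](C)CC)/C(OS(=O)(=O)C(F)(F)F)=C(\COC(C)=O)C(=O)OC)CO[Si](c2ccccc2)(c2ccccc2)C(C)(C)C
F6 | step 18 | triflate counterpart of 27 | OC/C=C(/C)[C@@H]1C=C[C@@]1(C[C@H](OC(=O)[C@H](C)CC)/C(OS(=O)(=O)C(F)(F)F)=C(\COC(C)=O)C(=O)OC)CO[Si](c2ccccc2)(c2ccccc2)C(C)(C)C
F7 | step 18 | triflate counterpart of 28 | OC[C@@H]2O[C@]2(C)[C@@H]1C=C[C@@]1(C[C@H](OC(=O)[C@H](C)CC)/C(OS(=O)(=O)C(F)(F)F)=C(\COC(C)=O)C(=O)OC)CO[Si](c3ccccc3)(c3ccccc3)C(C)(C)C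
F8 | step 18 | triflate counterpart of 29 | O=C[C@@H]2O[C@]2(C)[C@@H]1C=C[C@@]1(C[C@H](OC(=O)[C@H](C)CC)/C(OS(=O)(=O)C(F)(F)F)=C(\COC(C)=O)C(=O)OC)CO[Si](c3ccccc3)(c3ccccc3)C(C)(C)C
F9 | step 23 | (Z)-enal (C6 = CHO, C4=C5 alkene kept) | O=C/C=C(/C)[C@@H]1C=C[C@@]1(C[C@H](OC(=O)[C@H](C)CC)/C(I)=C(\COC(C)=O)C(=O)OC)CO[Si](c2ccccc2)(c2ccccc2)C(C)(C)C
F10 | step 23 | cyclooctene butenolide (C4=C5 alkene, (6R)) | CC[C@@H](C)C(=O)O[C@H]1C[C@@]3(CO[Si](c4ccccc4)(c4ccccc4)C(C)(C)C)C=C[C@H]3/C(C)=C\[C@H]2OC(=O)C(COC(C)=O)=C12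
F11 | step 23 | bromohydrin (OH on C4, Br on C5) | CC[C@@H](C)C(=O)O[C@H]1C[C@@]3(CO[Si](c4ccccc4)(c4ccccc4)C(C)(C)C)C=C[C@H]3[C@@](C)(O)[C@H](Br)[C@H]2OC(=O)C(COC(C)=O)=C12
F12 | step 28 | 1,10-epoxy C14 aldehyde | CC[C@@H](C)C(=O)O[C@H]1C[C@@]2(C=O)O[C@@H]2/C=C\[C@@]2(C)O[C@H]2[C@H]2OC(=O)C(COC(C)=O)=C12
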